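**Assumptions (one line):** the target is taken exactly as drawn, i.e. the (2R,3R)-trans-flavanonol with an (R)-configured side chain; compounds 1, 3, 5, 8 and 10 are treated as catalogue chemicals. The sense of induction of the two chiral catalysts (steps 2 and 7) is my best recollection and must be confirmed on the first run; both ligand antipodes are commercial.

## Retrosynthetic overview

1. The C ring is formed last, in one flask: an A-ring aryllithium is acylated by an enantiopure B-ring glycidic amide (C4–C4a), then acid unmasks the phenols and the epoxide closes O1–C2. This step breaks the A-ring symmetry.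
2. The A ring comes from C2v-symmetric 5-methoxyresorcinol. The side chain goes on at the unique carbon between the two protected oxygens, so no regiochemical question arises.
3. The side-chain stereocentre and the isopropenyl group are made together by Cu-catalysed asymmetric SN2′ alkylation of (E)-1,4-dibromo-2-methylbut-2-ene.
4. The B ring and C2/C3 come from 2,4-dihydroxybenzaldehyde by olefination to an enamide and catalytic asymmetric epoxidation (sets C3; C2 follows on ring closure).
5. Ring order: A and B rings are bought aromatic; only the pyranone ring is built.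

Compound numbers follow first appearance in the forward route.

## Route

**Step 1**
Reactants: 1, 4-bromo-2-methylbutan-2-ol
Product: 2, [(4-bromo-2-methylbutan-2-yl)oxy]triethylsilane
Conditions: TESOTf, 2,6-lutidine, CH2Cl2, 0 °C → rt
Reagents that add atoms: triethylsilyl triflate, CC[Si](CC)(CC)OS(=O)(=O)C(F)(F)F
Why: Silylation of a hindered tertiary alcohol with a silyl triflate; the TES ether masks the OH through the Grignard and organolithium steps and falls off in the final acid step.

**Step 2**
Reactants: 2; 3, (E)-1,4-dibromo-2-methylbut-2-ene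
Product: 4, (3S)-3-(bromomethyl)-2,6-dimethyl-6-[(triethylsilyl)oxy]hept-1-ene
Conditions: (i) 2, Mg, Et2O, rt; (ii) slow addition to 3, CuBr·SMe2 (3 mol %), (R,Rp)-Taniaphos (3.6 mol %; antipode chosen to give the S bromide), CH2Cl2, −78 °C
Reagents that add atoms: none
Why: Proposed new method: Cu-catalysed asymmetric allylic alkylation, extended from its closest precedents (Cu/Taniaphos SN2′ alkylation of 1,4-dibromobut-2-ene with Grignards; Cu/phosphoramidite alkylation of β-methyl allylic halides) to the 2-methyl dibromide. The chiral alkylcopper should add anti-SN2′ at C3 (the CH terminus) with loss of the C1 bromide, because the alternative SN2′ at C2 needs a tertiary Cu(III) allyl; this creates the (S) stereocentre and the isopropenyl group in one bond formation, and the surviving CH2Br is no longer allylic so it does not react again.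

**Step 3**
Reactants: 5, 5-methoxybenzene-1,3-diol (5-methoxyresorcinol)
Product: 6, 5-methoxy-1,3-bis(methoxymethoxy)benzene
Conditions: MOMCl, i-Pr2NEt, CH2Cl2, 0 °C → rt
Reagents that add atoms: chloromethyl methyl ether, COCCl
Why: Phenol O-alkylation (MOM acetal formation); the MOM groups protect the phenols and are the directing groups for both lithiations.

**Step 4**
Reactants: 6 (1.5 equiv); 4
Product: 7, 5-methoxy-1,3-bis(methoxymethoxy)-2-[(2R)-5-methyl-2-(prop-1-en-2-yl)-5-(triethylsilyloxy)hexyl]benzene
Conditions: 6, n-BuLi, THF, 0 °C; MgBr2·OEt2; then 4, CuI (10 mol %), TMEDA, LiOMe, 0 °C → rt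
Reagents that add atoms: none
Why: Directed ortho-metalation at the only carbon flanked by two MOM ethers, then transmetalation and Cu-catalysed SN2 coupling of the aryl Grignard with the primary bromide (Kumada-type sp2–sp3 coupling). The stereocentre is β to the reacting carbon and is untouched; the descriptor changes from S to R only because aryl replaces Br in the CIP ranking. Product 7 is still symmetrically substituted on the A ring.

**Step 5**
Reactants: 8, 2,4-dihydroxybenzaldehyde
Product: 9, 2,4-bis(methoxymethoxy)benzaldehyde
Conditions: MOMCl (2.5 equiv), i-Pr2NEt, CH2Cl2, 0 °C → rt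
Reagents that add atoms: chloromethyl methyl ether, COCCl
Why: MOM protection of both phenols (excess base and reagent overcome the H-bonded ortho-OH) so the aldehyde is electrophilic and the later nucleophilic epoxidation is not quenched.

**Step 6**
Reactants: 9; 10, diethyl [2-(morpholin-4-yl)-2-oxoethyl]phosphonate
Product: 11, (E)-3-[2,4-bis(methoxymethoxy)phenyl]-1-(morpholin-4-yl)prop-2-en-1-one
Conditions: NaH, THF, 0 °C → rt
Reagents that add atoms: none
Why: Horner–Wadsworth–Emmons olefination with a stabilised amide phosphonate gives the E-enamide; the morpholine amide is both a good substrate for lanthanide-catalysed epoxidation and a Weinreb-type acyl donor.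

**Step 7**
Reactants: 11
Product: 12, [(2R,3S)-3-[2,4-bis(methoxymethoxy)phenyl]oxiran-2-yl](morpholin-4-yl)methanone
Conditions: Sm(O-i-Pr)3 / (S)-BINOL / Ph3As=O (10 mol % each), TBHP (decane), 4 Å MS, THF, rt
Reagents that add atoms: tert-butyl hydroperoxide, CC(C)(C)OO
Why: Shibasaki lanthanide–BINOL nucleophilic asymmetric epoxidation of an α,β-unsaturated morpholine amide; the catalyst sets both epoxide carbons (trans, 2R,3S), and the α-carbon becomes C3 of the target with its C–O bond intact.

**Step 8 (key step)**
Reactants: 7; 12
Product: 14, (2R,3R)-2-(2,4-dihydroxyphenyl)-3,7-dihydroxy-8-[(2R)-5-hydroxy-5-methyl-2-(prop-1-en-2-yl)hexyl]-5-methoxy-2,3-dihydro-4H-chromen-4-one (the target), via non-isolated epoxy ketone 13, [(2R,3S)-3-[2,4-bis(methoxymethoxy)phenyl]oxiran-2-yl]{6-methoxy-2,4-bis(methoxymethoxy)-3-[(2R)-5-methyl-2-(prop-1-en-2-yl)-5-(triethylsilyloxy)hexyl]phenyl}methanone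
Conditions: 7, n-BuLi, TMEDA, THF, 0 °C; 12, −78 → −40 °C; then HCl/MeOH–THF (ca. 1 M), 0 → 35 °C, same flask
Reagents that add atoms: none
Why: Symmetry-breaking directed ortho-lithiation (the two remaining ring C–H of 7 are equivalent, so only one aryllithium forms) and acylation by the morpholine amide (stable tetrahedral intermediate, no over-addition) give 13. Acid then removes the four MOM groups and the TES group, and the one phenol ortho to the ketone opens the epoxide 6-endo at the benzylic carbon, which is activated by the o,p-dioxygenated B ring. C3 keeps the epoxide α-configuration (R), and C2 becomes R by inversion; any SN1 leakage to the cis isomer converges on the thermodynamically favoured 2,3-trans product under the same acid. Mild temperature spares the isopropenyl group and the tertiary alcohol.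

## Compound list

1 | 4-bromo-2-methylbutan-2-ol | CC(C)(O)CCBr | starting material
2 | [(4-bromo-2-methylbutan-2-yl)oxy]triethylsilane | CC[Si](CC)(CC)OC(C)(C)CCBr | intermediate
3 | (E)-1,4-dibromo-2-methylbut-2-ene | BrC/C(C)=C/CBr | starting material
4 | (3S)-3-(bromomethyl)-2,6-dimethyl-6-[(triethylsilyl)oxy]hept-1-ene | C=C(C)[C@H](CCC(C)(C)O[Si](CC)(CC)CC)CBr | intermediate
5 | 5-methoxybenzene-1,3-diol | COc1cc(O)cc(O)c1 | starting material
6 | 5-methoxy-1,3-bis(methoxymethoxy)benzene | COCOc1cc(OC)cc(OCOC)c1 | intermediate
7 | 5-methoxy-1,3-bis(methoxymethoxy)-2-[(2R)-5-methyl-2-(prop-1-en-2-yl)-5-(triethylsilyloxy)hexyl]benzene | C=C(C)[C@H](CCC(C)(C)O[Si](CC)(CC)CC)Cc1c(OCOC)cc(OC)cc1OCOC | intermediate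
8 | 2,4-dihydroxybenzaldehyde | O=Cc1ccc(O)cc1O | starting material
9 | 2,4-bis(methoxymethoxy)benzaldehyde | O=Cc1ccc(OCOC)cc1OCOC | intermediate
10 | diethyl [2-(morpholin-4-yl)-2-oxoethyl]phosphonate | CCOP(=O)(OCC)CC(=O)N1CCOCC1 | starting material
11 | (E)-3-[2,4-bis(methoxymethoxy)phenyl]-1-(morpholin-4-yl)prop-2-en-1-one | O=C(/C=C/c1ccc(OCOC)cc1OCOC)N1CCOCC1 | intermediate
12 | [(2R,3S)-3-[2,4-bis(methoxymethoxy)phenyl]oxiran-2-yl](morpholin-4-yl)methanone | O=C(N1CCOCC1)[C@@H]1O[C@H]1c1ccc(OCOC)cc1OCOC | intermediate
13 | [(2R,3S)-3-[2,4-bis(methoxymethoxy)phenyl]oxiran-2-yl]{6-methoxy-2,4-bis(methoxymethoxy)-3-[(2R)-5-methyl-2-(prop-1-en-2-yl)-5-(triethylsilyloxy)hexyl]phenyl}methanone | C=C(C)[C@H](CCC(C)(C)O[Si](CC)(CC)CC)Cc1c(OCOC)cc(OC)c(C(=O)[C@@H]2O[C@H]2c2ccc(OCOC)cc2OCOC)c1OCOC | intermediate (not isolated)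
14 | (2R,3R)-2-(2,4-dihydroxyphenyl)-3,7-dihydroxy-8-[(2R)-5-hydroxy-5-methyl-2-(prop-1-en-2-yl)hexyl]-5-methoxy-2,3-dihydro-4H-chromen-4-one | C=C(C)[C@H](CCC(C)(C)O)Cc1c(O)cc(OC)c2c1O[C@H](c1ccc(O)cc1O)[C@@H](O)C2=O | target

## Summary

**Total steps:** 8.
**Longest linear sequence:** 4 steps (1 → 2 → 4 → 8, or 5 → 6 → 7 → 8).

**Three steps most likely to fail, with fallbacks:**

1. **Step 2 (Cu-catalysed asymmetric SN2′ on the 2-methyl dibromide).** Regio- and enantioselectivity on this substrate are unproven. Fallback: run the alkylation on the literature substrate (E)-1,4-dibromobut-2-ene to get the 2-vinyl analogue of 4, couple it as in step 4, then convert vinyl to isopropenyl by Wacker oxidation and non-basic (Petasis) methylenation before step 8. This costs two extra steps.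

2. **Step 4 (Cu-catalysed coupling of a di-ortho-substituted aryl Grignard with a β-branched homoallylic bromide).** The coupling may be slow, or E2 may give the diene. Fallback: reverse the polarity. Quench the aryllithium of 6 with I2, convert 4 to the alkylzinc bromide (Zn, LiCl), and join them by Pd/CPhos Negishi coupling. This costs one extra step.

3. **Step 8 (one-flask acylation and acid cascade).** The aryllithium may deprotonate rather than add to 12, or the acid stage may cyclise the isopropenyl group onto a neighbouring phenol or cause aryl migration. Fallback: go through the chalcone. Trap the aryllithium of 7 with N-methoxy-N-methylacetamide, condense with 9 (Claisen–Schmidt), epoxidise with poly-L-leucine/H2O2 (Juliá–Colonna), then deprotect and cyclise as a separate step under non-protic conditions (TMSOTf/2,2′-bipyridyl, then HF·pyridine for the TES group).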